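The readings were generated by integration on assumed constants; scatter was added.

**The question.** What stands in the red flask at 10 min, with c(starting material) = 0.50 M, and has it stopped? We count turnovers.

| flask | starting material | remark | time |
|---|---|---|---|
| red | 0.50 M | the very flask that is asked about, followed so far |  |
| grey | 1 M | run made earlier |  |
| flask | 0.50 M |  | 10 min |

red run (percent of the starting material charged)

| time / s | starting material / % | target / % |
|---|---|---|
| 10.0 | 36 | 9 |
| 15.0 | 20 | 13 |
| 25.0 | 9 | 16 |
| 40.0 | 6 | 18 |
| 80.0 | 3 | 21 |
| 120 | 3 | 21 |

grey run (percent of the starting material charged)

| time / min | starting material / % | target / % |
|---|---|---|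
| 0.500 | 7 | 20 |
| 1.00 | 5 | 20 |
| 1.50 | 1 | 22 |
| 2.50 | 3 | 21 |
| 4.00 | 4 | 19 |
| 8.00 | 5 | 20 |

(each reading ± 2 percentage points)

1. why nothing more happens at 10 min, or that something still does (it is still moving / forward and back rates have come level / all of the starting material has reacted)
2. how much of the starting material has reacted by 10 min
3. how much target there is at 10 min, in percent of the starting material charged
4. how much intermediate there is at 10 min, in percent of the starting material charged

- what may be going on: starting material <-> intermediate; target <-> isomer of the product; intermediate <-> target
- the reaction counts as stopped when no species that holds the starting material changes by six tenths of a point or more over the second half of the time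

**First count.** A turnover count is the time divided by a half-life. Red starting material falls from 36% to 20% between 10.0 s and 15.0 s, which reads as a half-life of 5.90 s. But target arrives behind it, so this half-life may be too short for the whole flask.

**Better count.** Late readings of target, red from 80.0 s and grey from 1.50 min, average 20.7%. Between 10.0 s and 40.0 s, red target's distance from that plateau halves every 14.1 s. This target half-life is longer than the first one, and 10 min holds 42.6 of them.

**Two doubts.** The last gap used is 2.7 percentage points, close to the scatter, so the half-life is rough. Yet 3 times that half-life still leaves 14.2 turnovers. A slower step might hide, but grey target, at twice the charge, reads 22% at 1.50 min and 20% at 8.00 min, flat within the scatter. That speaks for the measured species, not for the unmeasured pair.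

**Our estimate.** The matching late starting material readings average 3.17%, with a standard error of 0.82 points, so we read that average as above zero. We expect equilibrium (thermodynamic control), with 96.8% reacted and target at the plateau. That leaves 76.1% for intermediate and isomer of the product, and we find no reading that splits it.

**The forecast.** It says forward and back rates have come level, with 96.7% reacted, 20.5% target and 40% intermediate, this last “a rough estimate, with a wide range”. Its conversion differs from ours by 0.13 points and its target by 0.20 points.

**The flask.** The simulation gives forward and back rates have come level, with 96.7% reacted, 20.2% target and 69.5% intermediate.

    starting material ⇌ intermediate (K = 21.0, k = 0.110 /s)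
    target ⇌ isomer of the product (K = 0.350, k = 0.00530 /s)
    intermediate ⇌ target (K = 0.290, k = 0.0290 /s)

**Earlier reading.** The forecast's intermediate stands 30 points below the flask's. Over the second half of the time in the asked flask, our 42.6 turnovers go with a largest change of 0.083 points. Read at 4.0 min, the same flask has 17.0 turnovers of 14.1 s, and it shows 96.7% reacted, 20.2% target and 69.7% intermediate. Its isomer of the product, unmeasured in the runs, stands at 6.84%, against 7.05% at 10.0 min.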